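A small charge of D, 3.00 equiv on Q at 0.020 M, is my flask, and I ask what it holds as X at 3.0 h.

| flask | Q | D | remark | time |
|---|---|---|---|---|
| west | 0.020 M | 4.2 equiv | run made earlier |  |
| north-west | 0.020 M | 6.6 equiv | run made earlier |  |
| south-west | 0.030 M | 3 equiv | run made earlier |  |
| flask | 0.020 M | 3.00 equiv |  | 3.0 h |

| run | time / h | X / % | Q / % |
|---|---|---|---|
| west | 0.417 | 18.6 | 0 |
| west | 0.833 | 15.7 | 1.3 |
| west | 1.33 | 14.3 | 1.1 |
| west | 1.50 | 16.7 | 0 |
| west | 2.00 | 15.7 | 0 |
| west | 2.50 | 14.6 | 0 |
| west | 3.00 | 16.4 | 1.8 |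
| north-west | 0.417 | 12.6 | 0.4 |
| north-west | 0.833 | 10.6 | 1.0 |
| north-west | 1.33 | 12.5 | 0 |
| north-west | 1.50 | 12.7 | 0 |
| north-west | 2.00 | 11.0 | 0.2 |
| north-west | 2.50 | 12.9 | 0 |
| north-west | 3.00 | 12.1 | 0 |
| south-west | 0.250 | 23.2 | 10.5 |
| south-west | 0.833 | 21.5 | 0 |
| south-west | 1.33 | 20.2 | 0 |
| south-west | 2.00 | 20.1 | 0 |
| south-west | 3.00 | 19.0 | 0 |

(each reading ± 1 percentage point)

- the numbers in the tables scatter with a standard deviation of 1 percentage point

- equivalents of D to Q, everything else as given, that leave most X at 3.0 h
- the amount of X then, in percent of the Q charged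
- the amount of X with the amounts as given

I take the pace first. In the south-west run Q reads 10.5% of its charge at 0.250 h, an average pace of 9.02 h⁻¹. If the pace follows D, the smaller charge of D in my flask slows it by a factor 0.667. Even if each Q takes two D, the fraction of D remaining is 0.333, which slows it again. Together these give a cautious estimate of the pace in my flask, 2.00 h⁻¹, so I reckon a lifetime of Q there of about 0.500 h, shorter than 3.0 h. So for my flask I look to the level of X rather than to the clock.

The west and north-west runs have the Q of my flask, and I average their X readings, which show no steady drift, to 16.0% and 12.1%. The zero of my scale is X indifferent to D. Between these two runs, raising D by a factor 1.57 goes with X lower by a factor 1.32, so I read, with the scatter of the readings on it, that X falls as the equivalents to the power 0.626. I call this power the D-slope, an apparent order in D. Carried from west to my flask, it gives 19.8%.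

The forecast is higher, at 25%, and puts the best charge at 1.5 equiv with 45%: “Cutting D should favour X until D runs out before Q does”.

    X ⇌ E (K = 1.90, k = 0.0770 min⁻¹)
    X → L (k = 2.30 × 10⁻⁵ min⁻¹)
    Q + D → X + Z (k = 2.70 M⁻¹ min⁻¹)
    D + X ⇌ G + Z (K = 1.90, k = 6.50 M⁻¹ min⁻¹)

The flask gives 19.9%, and its best charge is 1.23 equiv with 29.7%. Run to 30.0 h, the flask still holds 19.8% of X. The D-slope of 0.626 gave 19.8% for this flask, and for the same flask with 5.10 equiv of D it gives 14.2%, where that neighbour holds 14.1%.

(The numbers in the tables were generated by integration with constants of no real substance; scatter was added.)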